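The readings are simulated for an exercise; the scatter is artificial.

The closed, stirred vessel holds electrophile, nucleophile and protic impurity, and the runs so far are early readings of this same flask.

the same everywhere: electrophile 0.80 M
- gamma: nucleophile 1.5 equiv; protic impurity 0.80 M; the very flask that is asked about, followed so far
- flask: nucleophile 1.50 equiv; protic impurity 0.800 M; time 20 min

- gamma (time / min: electrophile / %, product / %): 1.50: 71, 15; 3.00: 56, 28; 5.00: 44, 31; 6.00: 39, 36; 8.00: 30, 41

(standard deviation of a reading: 2 percentage points)

- what has gone from electrophile into another species counts as reacted, even if it can come back
- the earlier runs do not show how much of nucleophile is bound; that part of a forecast is a guess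

* part of the electrophile that has reacted at 20 min
* share of the unused nucleophile that is free and not bound as protonated nucleophile, at 20 min

The bench rule for this charge names the electrophile as limiting reagent and expects what is consumed to appear as product. That rule assumes the spare nucleophile covers any other taker. Protic impurity per electrophile over spare nucleophile is 2.00, above 1, so if the impurity takes nucleophile one for one, the spare nucleophile does not cover it. The readings also part from the rule: at 8.00 min, 70.0% of the charge has gone, yet product is 41%.

So we follow one electrophile molecule to its fork. We carry the product odds, a selectivity factor: product made per electrophile gone elsewhere. The last reading gives 1.41, with the scatter of 2 percentage points in it. A molecule that reacts therefore becomes product with chance 58.6%, and we commit to that share at 20 min. If the other route needs no partner, the odds scale with the charge at fixed equivalents.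

The forecast gave 90% reacted and 55% of the unused nucleophile free, with “a side channel or a reversible reservoir” taking the rest.

The flask gives 79.2% reacted and 14.9% free. Beside product at 45.0%, the dormant form holds 34.3% of the charge at 20.0 min. Our share applied to 79.2% gives 46.4% of the charge as product.

    nucleophile + protic impurity → quenched reagent (k = 0.00250 M⁻¹ s⁻¹)
    electrophile + nucleophile → acid set free + product (k = 0.00260 M⁻¹ s⁻¹)
    electrophile ⇌ dormant form (K = 1.80, k = 0.00130 s⁻¹)
    nucleophile + acid set free ⇌ protonated nucleophile, settled at all times (K = 280 M⁻¹)

With electrophile at 0.20 M and the equivalents held, the ratio of charges turns the odds into 0.353, a share of 26.1%. That neighbour flask computes to 67.8% reacted and 19.3% product, a share of 28.5%.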